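The target is 3',5'-diprenylkaempferol (flavonoid numbering). C4 is a ketone carbon held between C4a of the 5,7-dioxygenated ring A and the oxygen-bearing C3. It is therefore an aroyl carbon on the α-carbon of an α-oxy ketone, and it can enter as carbon monoxide.
Cuts: O1–C2 (cyclodehydration); C4a–C4 and C4–C3 together (aryl iodide + CO + ketone enolate); C2–C1' (aryllithium + Weinreb amide); the two ring B aryl–prenyl bonds (ortho C-alkylation of a phenoxide).
Forward: rings A and B are bought as phloroglucinol and 4-bromophenol. Ring B receives its prenyl groups and then the C2–C3 unit. CO joins C3 to ring A in an open-chain 1,3-diketone, and ring C closes last, in the flask in which all MOM groups fall.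
Stereochemistry: the target has no stereocentre and no E/Z alkene. The only stereocentre on the way (the central diketone carbon, later C3) is racemic, enolisable and erased when ring C becomes aromatic.

Key step: step 8

Assumption: in step 9 the order of acetal loss and ring closure is not fixed, so 18 is drawn as the fully unmasked open form; MOM = methoxymethyl, dppp = 1,3-bis(diphenylphosphino)propane.

Step 1
Reactants: 1 phloroglucinol; 2 chloromethyl methyl ether (MOMCl)
Product: 3 1,3,5-tris(methoxymethoxy)benzene
Conditions: NaH (3.5 equiv), MOMCl (3.5 equiv), DMF, 0 °C to rt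
Reagents that add atoms: chloromethyl methyl ether (2), COCCl
Why: Threefold Williamson-type O-alkylation, in which the hard electrophile MOMCl attacks the phenoxide oxygens in DMF, is the standard acetal protection of phloroglucinol.

Step 2
Reactants: 3 1,3,5-tris(methoxymethoxy)benzene
Product: 5 2-iodo-1,3,5-tris(methoxymethoxy)benzene, via aryllithium 4 (not isolated)
Conditions: n-BuLi (1.1 equiv), THF, 0 °C; I2 (1.2 equiv), THF, −78 °C to rt; aq Na2S2O3
Reagents that add atoms: n-butyllithium, [Li]CCCC (lithium of 4 only); iodine, II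
Why: In this directed ortho-metalation every ring C–H lies between two coordinating MOM-oxy groups and all three are equivalent, so one aryllithium forms and its iodinolysis can only give the mono-iodide.

Step 3
Reactants: 6 methyl glycolate; 2 chloromethyl methyl ether
Product: 7 methyl 2-(methoxymethoxy)acetate
Conditions: MOMCl (1.3 equiv), iPr2NEt (1.5 equiv), CH2Cl2, 0 °C to rt
Reagents that add atoms: chloromethyl methyl ether (2), COCCl
Why: This is a routine MOM acetalisation of a primary alcohol under amine base, which leaves the methyl ester untouched.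

Step 4
Reactants: 7 methyl 2-(methoxymethoxy)acetate
Product: 8 N-methoxy-2-(methoxymethoxy)-N-methylacetamide
Conditions: MeNH(OMe)·HCl (1.5 equiv), iPrMgCl (3.0 equiv), THF, −20 to 0 °C
Reagents that add atoms: N,O-dimethylhydroxylamine hydrochloride, CNOC.Cl
Why: Aminolysis of the ester by the magnesium amide made from the amine salt and iPrMgCl is the usual direct ester-to-Weinreb-amide conversion, and the acetal is inert to it.

Step 5
Reactants: 9 4-bromophenol; 10 prenyl bromide (1-bromo-3-methylbut-2-ene)
Product: 11 4-bromo-2,6-bis(3-methylbut-2-enyl)phenol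
Conditions: prenyl bromide (2.5 equiv), KOH (3 equiv), H2O, rt, vigorous stirring
Reagents that add atoms: prenyl bromide (10), CC(C)=CCBr
Why: In this ortho C-alkylation of an ambident phenoxide, water ties up the oxygen by hydrogen bonding, so the soft allylic bromide is attacked by the ring carbons in SN2 fashion (linear prenyl retained), the para bromine leaves only the two ortho sites open, and the double prenylation is established for para-halophenols.

Step 6
Reactants: 11 4-bromo-2,6-bis(3-methylbut-2-enyl)phenol; 2 chloromethyl methyl ether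
Product: 12 5-bromo-2-(methoxymethoxy)-1,3-bis(3-methylbut-2-enyl)benzene
Conditions: NaH (1.3 equiv), MOMCl (1.3 equiv), DMF, 0 °C to rt
Reagents that add atoms: chloromethyl methyl ether (2), COCCl
Why: In this Williamson-type MOM protection the small, reactive MOMCl reaches the sodium phenoxide despite the two flanking prenyl groups.

Step 7
Reactants: 12 5-bromo-2-(methoxymethoxy)-1,3-bis(3-methylbut-2-enyl)benzene; 8 N-methoxy-2-(methoxymethoxy)-N-methylacetamide
Product: 14 2-(methoxymethoxy)-1-[4-(methoxymethoxy)-3,5-bis(3-methylbut-2-enyl)phenyl]ethanone, via aryllithium 13 (not isolated)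
Conditions: n-BuLi (1.05 equiv), THF, −78 °C; 8 (1.2 equiv), −78 to −20 °C; aq NH4Cl
Reagents that add atoms: n-butyllithium, [Li]CCCC (lithium of 13 only)
Why: In this Weinreb ketone synthesis bromine–lithium exchange at −78 °C outruns deprotonation of the benzylic allylic CH2 groups (both positions ortho to the MOM ether are blocked), and the N-methoxy-N-methylamide delivers the ketone without over-addition.

Step 8
Reactants: 5 2-iodo-1,3,5-tris(methoxymethoxy)benzene; 14 2-(methoxymethoxy)-1-[4-(methoxymethoxy)-3,5-bis(3-methylbut-2-enyl)phenyl]ethanone; 15 carbon monoxide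
Product: 17 2-(methoxymethoxy)-1-[4-(methoxymethoxy)-3,5-bis(3-methylbut-2-enyl)phenyl]-3-[2,4,6-tris(methoxymethoxy)phenyl]propane-1,3-dione (racemic), via sodium enolate 16 (not isolated)
Conditions: 14 (2.1 equiv), NaN(SiMe3)2 (2.1 equiv), THF, 0 °C; then 5 (1.0 equiv), Pd(dba)2 (5 mol %), dppp (6 mol %), CO (1 atm), 1,4-dioxane, 80 °C; aq NH4Cl; surplus 14 recovered
Reagents that add atoms: carbon monoxide (15), [C-]#[O+]; NaN(SiMe3)2, [Na+].C[Si](C)(C)[N-][Si](C)(C)C (sodium of 16 only)
Why: Zerovalent palladium inserts into the C–I bond of 5, CO migrates into the crowded aryl–palladium bond (C4a–C4) to give an aroylpalladium iodide, enolate 16 displaces iodide, and reductive elimination from the carbon-bound palladium enolate forms C4–C3, which is the known carbonylative α-arylation of aryl alkyl ketones with aryl iodides to 1,3-diketones (closest cases: propiophenone-type enolates). No ring closes in this step. The one new stereocentre, the central carbon, arises racemic with no controlling element and needs none, since it is enolisable and ends as sp2 C3. Carbonylation must outrun direct α-arylation, and the two ortho MOM-oxy groups of 5 secure this, because CO insertion relieves their strain whereas aryl–carbon reductive elimination onto a secondary enolate is blocked by them. C-acylation must outrun O-acylation, which the cis-chelating dppp favours by holding acyl and enolate carbon side by side, and any enol ester that does form should be funnelled by surplus enolate to the more stable diketone anion. The second equivalent of 16 takes up the acidic proton of 17 and returns 14, while the MOM ethers and the trisubstituted prenyl alkenes are inert to base, CO and catalyst.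

Step 9
Reactants: 17 2-(methoxymethoxy)-1-[4-(methoxymethoxy)-3,5-bis(3-methylbut-2-enyl)phenyl]-3-[2,4,6-tris(methoxymethoxy)phenyl]propane-1,3-dione
Product: 19 3,5,7-trihydroxy-2-[4-hydroxy-3,5-bis(3-methylbut-2-enyl)phenyl]chromen-4-one (target), via unmasked diketone 18 (not isolated)
Conditions: 3 M HCl, MeOH, 50 °C, stopped as soon as conversion is complete
Reagents that add atoms: none
Why: Acid-catalysed transacetalisation to methanol strips all five MOM groups, and either of the two equivalent ortho phenols of ring A then adds to the ring B ketone (6-exo-trig hemiketal) and water is lost, which is the classical cyclodehydration of 2-oxygenated 1-(2-hydroxyaryl)-1,3-diketones to flavonols; no oxidant is needed because 17 is already at the flavonol oxidation level, and dilute methanolic HCl is the customary MOM cleavage for prenylated flavonoids.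

Compound list
1 | phloroglucinol (benzene-1,3,5-triol) | Oc1cc(O)cc(O)c1 | starting material
2 | chloromethyl methyl ether (MOMCl) | COCCl | starting material
3 | 1,3,5-tris(methoxymethoxy)benzene | COCOc1cc(OCOC)cc(OCOC)c1 | intermediate
4 | 2,4,6-tris(methoxymethoxy)phenyllithium (in situ) | [Li]c1c(OCOC)cc(OCOC)cc1OCOC | intermediate
5 | 2-iodo-1,3,5-tris(methoxymethoxy)benzene | COCOc1cc(OCOC)c(I)c(OCOC)c1 | intermediate
6 | methyl glycolate | COC(=O)CO | starting material
7 | methyl 2-(methoxymethoxy)acetate | COCOCC(=O)OC | intermediate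
8 | N-methoxy-2-(methoxymethoxy)-N-methylacetamide | COCOCC(=O)N(C)OC | intermediate
9 | 4-bromophenol | Oc1ccc(Br)cc1 | starting material
10 | prenyl bromide (1-bromo-3-methylbut-2-ene) | CC(C)=CCBr | starting material
11 | 4-bromo-2,6-bis(3-methylbut-2-enyl)phenol | CC(C)=CCc1cc(Br)cc(CC=C(C)C)c1O | intermediate
12 | 5-bromo-2-(methoxymethoxy)-1,3-bis(3-methylbut-2-enyl)benzene | COCOc1c(CC=C(C)C)cc(Br)cc1CC=C(C)C | intermediate
13 | 4-(methoxymethoxy)-3,5-bis(3-methylbut-2-enyl)phenyllithium (in situ) | [Li]c1cc(CC=C(C)C)c(OCOC)c(CC=C(C)C)c1 | intermediate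
14 | 2-(methoxymethoxy)-1-[4-(methoxymethoxy)-3,5-bis(3-methylbut-2-enyl)phenyl]ethanone | COCOCC(=O)c1cc(CC=C(C)C)c(OCOC)c(CC=C(C)C)c1 | intermediate
15 | carbon monoxide | [C-]#[O+] | starting material
16 | sodium enolate of 14 (in situ; drawn as the chelated Z enolate, geometry of no consequence) | [Na+].[O-]/C(=C\OCOC)c1cc(CC=C(C)C)c(OCOC)c(CC=C(C)C)c1 | intermediate
17 | 2-(methoxymethoxy)-1-[4-(methoxymethoxy)-3,5-bis(3-methylbut-2-enyl)phenyl]-3-[2,4,6-tris(methoxymethoxy)phenyl]propane-1,3-dione (racemic) | COCOC(C(=O)c1c(OCOC)cc(OCOC)cc1OCOC)C(=O)c1cc(CC=C(C)C)c(OCOC)c(CC=C(C)C)c1 | intermediate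
18 | 2-hydroxy-1-[4-hydroxy-3,5-bis(3-methylbut-2-enyl)phenyl]-3-(2,4,6-trihydroxyphenyl)propane-1,3-dione (racemic, in situ) | OC(C(=O)c1c(O)cc(O)cc1O)C(=O)c1cc(CC=C(C)C)c(O)c(CC=C(C)C)c1 | intermediate
19 | 3,5,7-trihydroxy-2-[4-hydroxy-3,5-bis(3-methylbut-2-enyl)phenyl]chromen-4-one | CC(C)=CCc1cc(-c2oc3cc(O)cc(O)c3c(=O)c2O)cc(CC=C(C)C)c1O | target

Total step count: 9.
Longest linear sequence: 5 steps (steps 5, 6, 7, 8, 9, from 4-bromophenol).

Steps most likely to fail

1. Step 8.
- Risk: oxidative addition to the electron-rich, doubly ortho-substituted iodide may be slow under CO. Capture of the shielded aroylpalladium by a secondary, chelated enolate may then lag behind protodehalogenation, O-acylation or self-condensation of the enolate.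
- Fallback: an aldol–oxidation sequence in which C4 comes from DMF. It sets out from 3 and 14 and comes back at 17. Compound 3 is lithiated as in step 2, and 4 is quenched with DMF to give 2,4,6-tris(methoxymethoxy)benzaldehyde F1. Ketone 14 is deprotonated with LiN(iPr)2 in THF at −78 °C and added to F1. This gives 3-hydroxy-2-(methoxymethoxy)-1-[4-(methoxymethoxy)-3,5-bis(3-methylbut-2-enyl)phenyl]-3-[2,4,6-tris(methoxymethoxy)phenyl]propan-1-one F2 as a diastereomer mixture of no consequence. Dess–Martin periodinane buffered with NaHCO3 in CH2Cl2 then oxidises the benzylic carbinol to 17 without touching the prenyl or MOM groups.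

2. Step 5.
- Risk: competing O-alkylation, arrest at the monoprenyl stage and hydrolysis of the allylic bromide may erode throughput and make the separation laborious.
- Fallback: cross-coupling in place of phenoxide alkylation. It sets out from 9 and comes back at 12, so step 6 is skipped. Compound 9 is iodinated at both ortho positions (N-iodosuccinimide, catalytic TsOH, MeCN) to 4-bromo-2,6-diiodophenol F3. This is protected (NaH, 2, DMF) as 5-bromo-1,3-diiodo-2-(methoxymethoxy)benzene F4. A double Stille coupling with tributyl(3-methylbut-2-enyl)stannane (Pd(PPh3)4, LiCl, DMF, 80 °C) engages the two C–I bonds ahead of the C–Br bond and should give 12 with linear prenyl groups.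

3. Step 9.
- Risk: acid-induced addition of the liberated ring B phenol to a flanking prenyl alkene (chroman closure), or addition of solvent to the alkenes, may compete with the slower acetal cleavages.
- Fallback: the ring B phenol carries a fluoride-labile group, so the acid never meets an ortho-prenylphenol. It sets out from 11 and comes back at 19. Compound 11 is silylated (iPr3SiOTf, 2,6-lutidine, CH2Cl2) to [4-bromo-2,6-bis(3-methylbut-2-enyl)phenoxy]triisopropylsilane F5. The chemistry of step 7 (n-BuLi, then 8) gives 2-(methoxymethoxy)-1-[3,5-bis(3-methylbut-2-enyl)-4-(triisopropylsilyloxy)phenyl]ethanone F6. The chemistry of step 8 (NaN(SiMe3)2, 5, 15, Pd(dba)2, dppp) gives 2-(methoxymethoxy)-1-[3,5-bis(3-methylbut-2-enyl)-4-(triisopropylsilyloxy)phenyl]-3-[2,4,6-tris(methoxymethoxy)phenyl]propane-1,3-dione F7. Methanolic HCl removes the four MOM groups and closes ring C while the hindered aryl silyl ether stays on. The product is 3,5,7-trihydroxy-2-[3,5-bis(3-methylbut-2-enyl)-4-(triisopropylsilyloxy)phenyl]chromen-4-one F8. Bu4NF buffered with AcOH in THF at 0 °C finally releases 19.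

Further compounds
F1 | step 8 | 2,4,6-tris(methoxymethoxy)benzaldehyde | COCOc1cc(OCOC)c(C=O)c(OCOC)c1
F2 | step 8 | 3-hydroxy-2-(methoxymethoxy)-1-[4-(methoxymethoxy)-3,5-bis(3-methylbut-2-enyl)phenyl]-3-[2,4,6-tris(methoxymethoxy)phenyl]propan-1-one (racemic diastereomer mixture) | COCOC(C(O)c1c(OCOC)cc(OCOC)cc1OCOC)C(=O)c1cc(CC=C(C)C)c(OCOC)c(CC=C(C)C)c1
F3 | step 5 | 4-bromo-2,6-diiodophenol | Oc1c(I)cc(Br)cc1I
F4 | step 5 | 5-bromo-1,3-diiodo-2-(methoxymethoxy)benzene | COCOc1c(I)cc(Br)cc1I
F5 | step 9 | [4-bromo-2,6-bis(3-methylbut-2-enyl)phenoxy]triisopropylsilane | CC(C)=CCc1cc(Br)cc(CC=C(C)C)c1O[Si](C(C)C)(C(C)C)C(C)C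
F6 | step 9 | 2-(methoxymethoxy)-1-[3,5-bis(3-methylbut-2-enyl)-4-(triisopropylsilyloxy)phenyl]ethanone | COCOCC(=O)c1cc(CC=C(C)C)c(O[Si](C(C)C)(C(C)C)C(C)C)c(CC=C(C)C)c1
F7 | step 9 | 2-(methoxymethoxy)-1-[3,5-bis(3-methylbut-2-enyl)-4-(triisopropylsilyloxy)phenyl]-3-[2,4,6-tris(methoxymethoxy)phenyl]propane-1,3-dione (racemic) | COCOC(C(=O)c1c(OCOC)cc(OCOC)cc1OCOC)C(=O)c1cc(CC=C(C)C)c(O[Si](C(C)C)(C(C)C)C(C)C)c(CC=C(C)C)c1
F8 | step 9 | 3,5,7-trihydroxy-2-[3,5-bis(3-methylbut-2-enyl)-4-(triisopropylsilyloxy)phenyl]chromen-4-one | CC(C)=CCc1cc(-c2oc3cc(O)cc(O)c3c(=O)c2O)cc(CC=C(C)C)c1O[Si](C(C)C)(C(C)C)C(C)C
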